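A direct plan would join two preformed benzene rings at the ether oxygen and complete the halogen pattern afterwards. Guaiacol A1 would be coupled with 2,4-dibromo-1-iodobenzene A2 under copper catalysis (CuI, ligand, Cs2CO3) to the diaryl ether A3. BBr3 would free the phenol A4, and excess bromine would fill the four open positions of the phenol ring. Its weakest steps would be:
- the exhaustive bromination, because the last two positions of the phenol ring (meta to OH, flanked by bromine) should be no more reactive than the free ortho position of the dibromophenoxy ring, so the regiochemistry is left to chance;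
- the copper coupling, which must choose C–I over the ortho C–Br of the same ring and risks halogen scrambling or reduction;
- the methyl protection and its removal, which add two operations and no complexity.

**Plan of the new route.** Ring A is the tetrabromophenol ring (C1 OH, C2 ether O); ring B is the 2,4-dibromophenyl ring (C1 on O, H at C6).
- The retrosynthesis first re-closes the phenol oxygen onto ring B C6 (retro-elimination), then cuts ring B at C1–C2 and C5–C6 (retro-Diels–Alder, CO2 put back).
- This leaves 5,6,7,8-tetrabromo-1,4-benzodioxine and 3,5-dibromo-2-pyrone.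
- Enabling feature: ring A is a catechol and ring B has H at C6 beside the ether carbon C1, so the edge C1–C6 can be carried as the C=C of a 1,4-dioxine ring on both catechol oxygens; C2(Br)–C3(H)–C4(Br)–C5(H) is C3–C6 of the pyrone.
- Order of rings: ring A is bought fully brominated, the dioxine ring is closed, ring B is built last and the dioxine ring opens in the same operation.
- No aryl–oxygen coupling, no late bromination (all six Br arrive in the building blocks) and no protecting group occur; the free OH is the leaving group of the aromatisation.

Key step: step 4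

Remark: tetrabromocatechol, 1,2-dibromoethane and coumalic acid are taken as catalogue chemicals. Intermediates 4, 8 and 9 are racemic (one enantiomer drawn), and the target has no stereocentre.

Step 1
Reactants: 1 3,4,5,6-tetrabromobenzene-1,2-diol (tetrabromocatechol); 2 1,2-dibromoethane
Product: 3 5,6,7,8-tetrabromo-2,3-dihydro-1,4-benzodioxine
Conditions: K2CO3 (3 equiv), 2 (3 equiv), DMF, 90 °C
Reagents that add atoms: none
Why: Double Williamson etherification in which the first SN2 is followed by a fast 6-exo-tet closure; the O–CH2 bond made here later becomes the aryl ether bond of the target, so no aryl–oxygen coupling is needed, and no stereocentre is formed.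

Step 2
Reactants: 3 5,6,7,8-tetrabromo-2,3-dihydro-1,4-benzodioxine
Product: 5 5,6,7,8-tetrabromo-1,4-benzodioxine, via trans-2,3-dibromide 4 (not isolated)
Conditions: NBS (2.2 equiv), AIBN (cat.), PhCF3, reflux; filter, concentrate; then NaI (4 equiv), acetone, rt; aq Na2S2O3
Reagents that add atoms: N-bromosuccinimide NBS, O=C1CCC(=O)N1Br (its bromine stays only in intermediate 4)
Why: Wohl–Ziegler radical bromination can attack only the two O–CH2 groups (ring A has no hydrogen), and iodide then removes the vicinal bromines by anti elimination (reductive debromination), the established way from 1,4-benzodioxanes to 1,4-benzodioxines; the stereocentres of 4 vanish.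

Step 3
Reactants: 6 coumalic acid (2-oxo-2H-pyran-5-carboxylic acid)
Product: 7 3,5-dibromo-2H-pyran-2-one
Conditions: NBS (2.5 equiv), LiOAc (0.2 equiv), MeCN–H2O 9:1, rt, dark
Reagents that add atoms: N-bromosuccinimide NBS, O=C1CCC(=O)N1Br
Why: Hunsdiecker-type bromodecarboxylation (ipso attack of electrophilic bromine at C5, loss of CO2) together with electrophilic bromination at C3, the two pyrone positions conjugated to the ring oxygen; no stereocentre is formed.

Step 4
Reactants: 5 5,6,7,8-tetrabromo-1,4-benzodioxine; 7 3,5-dibromo-2H-pyran-2-one
Product: 11 3,4,5,6-tetrabromo-2-(2,4-dibromophenoxy)phenol, via bridged lactone cycloadduct 8 (not isolated), via cis-dihydrodibenzodioxine 9 (not isolated), via amidinium phenoxide 10 (not isolated)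
Conditions: 5 (1.5 equiv), 7 (1.0 equiv), PhMe, Ar, sealed tube, 110 → 150 °C; then DBU (1.5 equiv), THF, 0 °C → rt; 1 M HCl
Reagents that add atoms: 1,8-diazabicyclo[5.4.0]undec-7-ene DBU, C1CCC2=NCCCN2CC1 (it stays only in intermediate 10, as the cation)
Why: Proposed new method: the dibromopyrone (ambident diene, LUMO lowered by the lactone and two bromines) should add across its C3 and C6 to the enediol diether C=C of 5 in an inverse-electron-demand [4+2] cycloaddition, bridged lactone 8 should expel CO2 by retro-[4+2] to the cis-fused dihydrodibenzodioxine 9, and DBU should open the dioxine ring by anti β-elimination of the tethered tetrabromophenoxide, which aromatises ring B and gives phenoxide 10. The closest known reaction type is the cycloaddition of 2-pyrones (or 1,2,4,5-tetrazines) with enol ethers and ketene acetals followed by loss of CO2 (or N2) and elimination of alcohol to an arene; here the alcohol is a phenol that stays bound through the second oxygen. Ring B is closed by the intermolecular [4+2] mode, which forms its C1–C2 and C5–C6 bonds, while the six-membered dioxine ring is sacrificed. The four stereocentres of 8 and the two of 9 come from suprafacial addition to the cis alkene and are all erased, so the endo/exo ratio is irrelevant. The cycloaddition needs no regiocontrol because 5 is symmetric; the one selectivity needed is which C–O bond of 9 breaks, and the bromine pattern should secure it: the proton on the O–CH carbon next to C–Br is the more acidic one (the cyclohexadienyl anion then has both bromines on the nodal carbons beside the charge), and if the opening ionises instead, loss of the oxygen from the other O–CH carbon gives the cation with its charge on the bromine-bearing carbons, so both pathways keep the oxygen beside bromine and lead to the 2,4- and not the 3,5-dibromophenyl ether. Acidification turns 10 into 11 with all six C–Br bonds untouched.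

**Compound list**

1 | 3,4,5,6-tetrabromobenzene-1,2-diol (tetrabromocatechol) | Oc1c(O)c(Br)c(Br)c(Br)c1Br | starting material
2 | 1,2-dibromoethane | BrCCBr | starting material
3 | 5,6,7,8-tetrabromo-2,3-dihydro-1,4-benzodioxine | Brc1c(Br)c(Br)c2OCCOc2c1Br | intermediate
4 | trans-2,3,5,6,7,8-hexabromo-2,3-dihydro-1,4-benzodioxine (racemic) | Br[C@H]1Oc2c(Br)c(Br)c(Br)c(Br)c2O[C@@H]1Br | intermediate
5 | 5,6,7,8-tetrabromo-1,4-benzodioxine | Brc1c(Br)c(Br)c2OC=COc2c1Br | intermediate
6 | coumalic acid (2-oxo-2H-pyran-5-carboxylic acid) | O=C1C=CC(=CO1)C(O)=O | starting material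
7 | 3,5-dibromo-2H-pyran-2-one | O=C1OC=C(Br)C=C1Br | intermediate
8 | Diels–Alder adduct: 2-oxabicyclo[2.2.2]oct-7-en-3-one with Br at C4 and C7, whose C5 and C6 are the two O–CH carbons of the cis-fused tetrabromobenzodioxine ring (endo isomer drawn, endo/exo mixture expected, racemic) | O=C1O[C@@H]2C(Br)=C[C@@]1(Br)[C@H]3Oc4c(Br)c(Br)c(Br)c(Br)c4O[C@@H]23 | intermediate
9 | cis-1,3,6,7,8,9-hexabromo-4a,10a-dihydrodibenzo[b,e][1,4]dioxine (racemic) | BrC1=CC(Br)=C[C@@H]2Oc3c(Br)c(Br)c(Br)c(Br)c3O[C@H]12 | intermediate
10 | 1,8-diazabicyclo[5.4.0]undec-7-enium 3,4,5,6-tetrabromo-2-(2,4-dibromophenoxy)phenoxide | [O-]c1c(Br)c(Br)c(Br)c(Br)c1Oc1ccc(Br)cc1Br.C1CCC2=[NH+]CCCN2CC1 | intermediate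
11 | 3,4,5,6-tetrabromo-2-(2,4-dibromophenoxy)phenol (no stereocentres) | Oc1c(Br)c(Br)c(Br)c(Br)c1Oc1ccc(Br)cc1Br | target

Total step count: 4. Longest linear sequence: 3 (steps 1, 2, 4).

**Steps most likely to fail**

Step 4 (proposed new method). The cycloaddition may be too slow for the 1,2-disubstituted enediol diether, whose oxygens are drained by the tetrabromoaryl ring, so that the pyrone decomposes first; or the dioxine ring may open in the wrong sense. The fallback uses known O-arylation chemistry, sets out from 1 and returns at 11. Monomethylation of 1 (MeI, 1 equiv, Li2CO3, DMF) would give 3,4,5,6-tetrabromo-2-methoxyphenol F1. O-Arylation of F1 with bis(2,4-dibromophenyl)iodonium chloride F2 (made from 1,3-dibromobenzene with iodyl sulfate (IO)2SO4 in H2SO4, then NaCl) in aqueous NaOH/dioxane at 80 °C would give 1,2,3,4-tetrabromo-5-(2,4-dibromophenoxy)-6-methoxybenzene F3. BBr3 in CH2Cl2 would cleave the methyl ether to 11.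

Step 2. The radical bromination may stop at the monobromide or proceed unselectively on the electron-poor substrate, or the α-bromo ether may hydrolyse before debromination. The fallback makes the C=C by dehydration, sets out from 1 and returns at 5. Treatment of 1 with chloroacetyl chloride (Et3N, then K2CO3, acetone) would give the lactone 5,6,7,8-tetrabromo-1,4-benzodioxin-2(3H)-one F4. Reduction with i-Bu2AlH (toluene, −78 °C) would give the racemic lactol 5,6,7,8-tetrabromo-2,3-dihydro-1,4-benzodioxin-2-ol F5. MsCl/Et3N would convert F5 through its methanesulfonate F6 into 5 by loss of methanesulfonic acid.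

Step 1. Intermolecular second alkylation to ethylene-bridged oligomers, or loss of HBr from the bromoethyl ether, may compete with ring closure. The fallback closes the ring in two separate events, sets out from 1 and returns at 3. Hydroxyethylation of 1 with ethylene carbonate (K2CO3 cat., DMF, 120 °C) would give 3,4,5,6-tetrabromo-2-(2-hydroxyethoxy)phenol F7. Intramolecular Mitsunobu etherification (PPh3, DIAD, THF, high dilution) would give 3.

**Further compounds**

F1 | step 4 | 3,4,5,6-tetrabromo-2-methoxyphenol | COc1c(O)c(Br)c(Br)c(Br)c1Br
F2 | step 4 | bis(2,4-dibromophenyl)iodonium chloride | Brc1ccc([I+]c2ccc(Br)cc2Br)c(Br)c1.[Cl-]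
F3 | step 4 | 1,2,3,4-tetrabromo-5-(2,4-dibromophenoxy)-6-methoxybenzene | COc1c(Oc2ccc(Br)cc2Br)c(Br)c(Br)c(Br)c1Br
F4 | step 2 | 5,6,7,8-tetrabromo-1,4-benzodioxin-2(3H)-one | O=C1COc2c(Br)c(Br)c(Br)c(Br)c2O1
F5 | step 2 | 5,6,7,8-tetrabromo-2,3-dihydro-1,4-benzodioxin-2-ol (racemic) | OC1COc2c(Br)c(Br)c(Br)c(Br)c2O1
F6 | step 2 | 5,6,7,8-tetrabromo-2,3-dihydro-1,4-benzodioxin-2-yl methanesulfonate (racemic) | CS(=O)(=O)OC1COc2c(Br)c(Br)c(Br)c(Br)c2O1
F7 | step 1 | 3,4,5,6-tetrabromo-2-(2-hydroxyethoxy)phenol | OCCOc1c(O)c(Br)c(Br)c(Br)c1Br
A1 | direct plan | guaiacol (2-methoxyphenol) | COc1ccccc1O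
A2 | direct plan | 2,4-dibromo-1-iodobenzene | Ic1ccc(Br)cc1Br
A3 | direct plan | 1-(2,4-dibromophenoxy)-2-methoxybenzene | COc1ccccc1Oc1ccc(Br)cc1Br
A4 | direct plan | 2-(2,4-dibromophenoxy)phenol | Oc1ccccc1Oc1ccc(Br)cc1Br
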